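**Retrosynthetic overview**
1. Feature: C1 of the cyclohexane ring C1–C6 is a glycolate-type quaternary carbon bonded to O1, the carboxyl carbon C7, C2 and C6. O1 is 1,3-cis to O3, and the trans C4/C5 oxygens can be traced back to a C4=C5 alkene. The array C7–C1–C6–C5=C4 is then the γ,δ-unsaturated acid left by an ester-enolate Claisen shift.
2. Endgame: the target comes from acid hydrolysis of the 3,4-diacylated 1,5-lactone (quinide). That comes from acylation of equatorial O3–H first and axial O4–H second. Quinide comes from O3–H-directed epoxidation of the cyclohexene diol acid, followed by opening at C5 by the C1 carboxyl.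
3. Key disconnection: the C1–C6 bond is made by [3,3] ring contraction of the silyl ketene acetal of a 3,5-bis(silyloxy)-6-vinyl δ-lactone in which the 5-OSi and 6-vinyl groups are cis.
4. δ-Lactone: the C3–C4 bond comes from syn-selective (Z)-γ-(methoxymethoxy)allylboration of the dioxolanone aldehyde made from (S)-malic acid. O3 is silylated before O4 is unmasked, so the six-membered and not the five-membered lactone closes.
5. Ring order: dioxolanone (temporary), δ-lactone, carbocycle (the δ-lactone is consumed), bridging γ-lactone (opened last).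

Key step: step 8

Assumption: the SMILES places O1, O3 and O4 on one face of the ring and O5 and C7 on the other, with C3 and C5 both R, which is the (−)-quinic acid series. The target locants C1–C7 and O1–O5 are used for every intermediate, and the three phenols are carried as acetates.

**Step 1**
Reactants: 1 (S)-malic acid
Product: 2 (S)-2-(2,2-dimethyl-5-oxo-1,3-dioxolan-4-yl)acetic acid
Conditions: Me2C(OMe)2, p-TsOH·H2O (cat.), rt
Reagents that add atoms: 2,2-dimethoxypropane, COC(C)(C)OC
Why: Acid-catalysed transketalisation closes the five-membered 1,3-dioxolan-4-one on the α-hydroxy acid unit, which masks O1 and C7 together, leaves the distal carboxyl (future C3) free and does not touch C1.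

**Step 2**
Reactants: 2 (S)-2-(2,2-dimethyl-5-oxo-1,3-dioxolan-4-yl)acetic acid
Product: 3 (S)-5-(2-hydroxyethyl)-2,2-dimethyl-1,3-dioxolan-4-one
Conditions: BH3·THF, THF, 0 °C → rt; H2O
Reagents that add atoms: none
Why: Chemoselective borane reduction, in which the free acid is reduced through its acyloxyborane much faster than the dioxolanone carbonyl.

**Step 3**
Reactants: 3 (S)-5-(2-hydroxyethyl)-2,2-dimethyl-1,3-dioxolan-4-one
Product: 4 (S)-2-(2,2-dimethyl-5-oxo-1,3-dioxolan-4-yl)acetaldehyde
Conditions: Dess–Martin periodinane, CH2Cl2, 0 °C → rt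
Reagents that add atoms: none
Why: Dess–Martin oxidation is base-free and only weakly acidic, which should avoid both β-elimination of O1 from the aldehyde and lactonisation of 3.

**Step 4**
Reactants: 4 (S)-2-(2,2-dimethyl-5-oxo-1,3-dioxolan-4-yl)acetaldehyde; 5 3-(methoxymethoxy)prop-1-ene
Product: 10 (S)-5-[(2R,3R)-2-hydroxy-3-(methoxymethoxy)pent-4-en-1-yl]-2,2-dimethyl-1,3-dioxolan-4-one, via allyllithium 6 (not isolated), via methoxyborate 7 (not isolated), via allylborane 8 (not isolated), via borinate 9 (not isolated)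
Conditions: 5, s-BuLi, THF, −78 °C; (−)-Ipc2BOMe; BF3·OEt2; 4, −78 °C; then 30% H2O2, pH 7 phosphate buffer, MeOH, 0 °C
Reagents that add atoms: sec-butyllithium, [Li]C(C)CC (lithium held only in 6 and 7); (−)-B-methoxydiisopinocampheylborane, COB([C@@H]1C[C@@H]2C[C@H]([C@H]1C)C2(C)C)[C@@H]1C[C@@H]2C[C@H]([C@H]1C)C2(C)C (boron, methoxy and isopinocampheyl groups held only in 7 to 9)
Why: Brown (Z)-γ-alkoxyallylboration, in which the chair Zimmerman–Traxler array turns the Z geometry of the internally chelated allyl unit into the syn O3/O4 relation, the isopinocampheyl groups derived from (+)-α-pinene send the allyl unit to the Si face of the aldehyde to set C3 and C4 both R under reagent control, and the buffered peroxide work-up spares the dioxolanone.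

**Step 5**
Reactants: 10 syn hydroxy MOM ether
Product: 11 (S)-5-[(2R,3R)-2-(tert-butyldimethylsilyloxy)-3-(methoxymethoxy)pent-4-en-1-yl]-2,2-dimethyl-1,3-dioxolan-4-one
Conditions: TBSOTf, 2,6-lutidine, CH2Cl2, −78 → 0 °C (on freshly prepared 10)
Reagents that add atoms: tert-butyldimethylsilyl triflate, CC(C)(C)[Si](C)(C)OS(=O)(=O)C(F)(F)F
Why: Silyl triflate silylation is fast at low temperature with a non-nucleophilic base, so O3 is capped before it can attack C7 and form the γ-lactone, which later leaves O4 as the only hydroxyl able to lactonise.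

**Step 6**
Reactants: 11 O3-silyl O4-MOM dioxolanone
Product: 13 (3S,5R,6R)-5-(tert-butyldimethylsilyloxy)-3-hydroxy-6-vinyltetrahydro-2H-pyran-2-one, via O4-hydroxy dioxolanone 12 (not isolated)
Conditions: PPTS, t-BuOH, 80 °C
Reagents that add atoms: none
Why: Mild acid acetal cleavage followed by transacylative lactonisation, in which the allylic MOM ether ionises unimolecularly to an oxocarbenium ion taken up by the solvent, acid desilylation would need attack at silicon that t-BuOH is too hindered to deliver, and the freed O4–H closes on the activated dioxolanone carbonyl with loss of acetone and no change at C1, C3 or C4.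

**Step 7**
Reactants: 13 α-hydroxy δ-lactone
Product: 14 (3S,5R,6R)-3,5-bis(tert-butyldimethylsilyloxy)-6-vinyltetrahydro-2H-pyran-2-one (5-silyloxy cis to 6-vinyl)
Conditions: TBSOTf, 2,6-lutidine, CH2Cl2, −78 → 0 °C
Reagents that add atoms: tert-butyldimethylsilyl triflate, CC(C)(C)[Si](C)(C)OS(=O)(=O)C(F)(F)F
Why: Routine silylation of a secondary α-hydroxy lactone, where any epimerisation at C1 would not matter because C1 becomes trigonal in the next step.

**Step 8**
Reactants: 14 (3S,5R,6R)-3,5-bis(tert-butyldimethylsilyloxy)-6-vinyltetrahydro-2H-pyran-2-one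
Product: 17 (1R,5R)-1,5-bis(tert-butyldimethylsilyloxy)cyclohex-3-ene-1-carboxylic acid, via silyl ketene acetal 15 (not isolated), via trimethylsilyl ester 16 (not isolated)
Conditions: LiN(i-Pr)2, Me3SiCl–Et3N (present from the start), THF, −78 °C → rt; solvent change to PhMe, 110 °C; then aq. citric acid, THF, rt
Reagents that add atoms: chlorotrimethylsilane, C[Si](C)(C)Cl (Me3Si held only in 15 and 16)
Why: LiN(i-Pr)2 removes H1 and Me3SiCl traps the lactone enolate on oxygen to give the endocyclic ketene acetal 15, in which the malate centre is erased; on heating, 15 undergoes the Ireland–Claisen [3,3] shift along C1=C7–O4–C4–C5=C6, making C1–C6 and C4=C5 while C4–O4 breaks, and mild acid then frees 17 from silyl ester 16. The closest known reaction type is the ester-enolate Claisen ring contraction of 6-alkenyl δ-valerolactones and of 6-alkenyl-1,4-dioxan-2-ones, the latter already bearing an oxygen on the enolate carbon as here. The carbocycle C1–C6 closes through the pericyclic C1–C6 bond formation itself, in a boat, bicyclo[2.2.2]octane-like array (bridgeheads C1 and C4; bridges C7–O4, C2–C3 and C5=C6) enforced by the C2–C3 tether, so the new ring alkene is necessarily cis. The one new stereocentre, C1, is controlled by C4, because the axial vinyl group can reach C1 only across its own face of the lactone; since O3 is cis to that vinyl group, C7 ends trans and O1 cis to O3, and the C4 centre is consumed. The step needs O- over C-silylation and rearrangement ahead of ketene acetal decay, which are secured by the in situ silyl chloride at −78 °C, by the absence of any leaving group on C2, and by the cis 5,6-pattern that lets the vinyl group go axial while the C3 silyloxy group stays equatorial.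

**Step 9**
Reactants: 17 (1R,5R)-1,5-bis(tert-butyldimethylsilyloxy)cyclohex-3-ene-1-carboxylic acid
Product: 18 (1R,5R)-1,5-dihydroxycyclohex-3-ene-1-carboxylic acid (O1 and O3 cis)
Conditions: 48% aq. HF, MeCN, 0 °C → rt; evaporation
Reagents that add atoms: none
Why: Fluoride-driven desilylation in an acidic medium cleaves both Si–O bonds, its by-product is volatile so the polar diol acid can be obtained by evaporation, and no lactone can form because O3 is trans to C7.

**Step 10**
Reactants: 18 (1R,5R)-1,5-dihydroxycyclohex-3-ene-1-carboxylic acid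
Product: 20 (1S,3R,4R,5R)-1,3,4-trihydroxy-6-oxabicyclo[3.2.1]octan-7-one (quinic acid 1,5-lactone; quinide), via epoxy acid 19 (not isolated)
Conditions: m-CPBA, CH2Cl2–MeCN, 0 °C → rt
Reagents that add atoms: 3-chloroperoxybenzoic acid, OOC(=O)c1cccc(Cl)c1
Why: Henbest-type hydroxyl-directed epoxidation should deliver oxygen to the face of the allylic O3–H while the axial carboxyl screens the other face, and epoxy acid 19 then undergoes 5-exo, trans-diaxial (Fürst–Plattner) opening by the carboxyl at C5 from the opposite face, setting O4 cis to O3 and O5 trans to it in one operation.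

**Step 11**
Reactants: 21 caffeic acid
Product: 22 (E)-3-(3,4-diacetoxyphenyl)acrylic acid
Conditions: Ac2O, pyridine, rt; H2O
Reagents that add atoms: acetic anhydride, CC(=O)OC(C)=O
Why: Phenol acetylation masks the catechol so that only the carboxyl acts as acyl donor later, and the aqueous quench hydrolyses any mixed anhydride.

**Step 12**
Reactants: 22 (E)-3-(3,4-diacetoxyphenyl)acrylic acid
Product: 23 (E)-3-(3,4-diacetoxyphenyl)acryloyl chloride
Conditions: (COCl)2, DMF (cat.), CH2Cl2, 0 °C → rt
Reagents that add atoms: oxalyl chloride, ClC(=O)C(=O)Cl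
Why: Vilsmeier-catalysed acid chloride formation is mild enough to leave the aryl acetates and the E alkene intact.

**Step 13**
Reactants: 20 quinide; 23 (E)-3-(3,4-diacetoxyphenyl)acryloyl chloride
Product: 24 3-O-[(E)-3,4-diacetoxycinnamoyl]-1,5-quinide
Conditions: 23 (1 equiv), pyridine, −20 → 0 °C
Reagents that add atoms: none
Why: Regioselective acylation with an acid chloride in pyridine, since in the rigid bicyclic lactone O3–H is the only equatorial secondary hydroxyl, O4–H is axial and O1–H is tertiary, so one equivalent at low temperature should acylate O3.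

**Step 14**
Reactants: 25 p-coumaric acid
Product: 26 (E)-3-(4-acetoxyphenyl)acrylic acid
Conditions: Ac2O, pyridine, rt; H2O
Reagents that add atoms: acetic anhydride, CC(=O)OC(C)=O
Why: Phenol acetylation, for the same reason as in step 11.

**Step 15**
Reactants: 26 (E)-3-(4-acetoxyphenyl)acrylic acid
Product: 27 (E)-3-(4-acetoxyphenyl)acryloyl chloride
Conditions: (COCl)2, DMF (cat.), CH2Cl2, 0 °C → rt
Reagents that add atoms: oxalyl chloride, ClC(=O)C(=O)Cl
Why: Vilsmeier-catalysed acid chloride formation, as in step 12.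

**Step 16**
Reactants: 24 3-O-[(E)-3,4-diacetoxycinnamoyl]-1,5-quinide; 27 (E)-3-(4-acetoxyphenyl)acryloyl chloride
Product: 28 3-O-[(E)-3,4-diacetoxycinnamoyl]-4-O-[(E)-4-acetoxycinnamoyl]-1,5-quinide
Conditions: 27, DMAP (cat.), pyridine–CH2Cl2, rt
Reagents that add atoms: none
Why: DMAP-catalysed acylation should take the remaining secondary (axial) O4–H well ahead of the tertiary O1–H next to the lactone carbonyl, while O5 and C7 stay locked in the lactone.

**Step 17**
Reactants: 28 3-O-[(E)-3,4-diacetoxycinnamoyl]-4-O-[(E)-4-acetoxycinnamoyl]-1,5-quinide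
Product: 29 (1R,3R,4S,5R)-3-O-caffeoyl-4-O-p-coumaroylquinic acid (target)
Conditions: 2 M aq. HCl–THF, rt
Reagents that add atoms: water, O
Why: In this acid-catalysed acyl-oxygen ester hydrolysis the three aryl acetates and the strained α-hydroxy γ-lactone should react faster than the conjugated cinnamates of secondary alcohols, the low pH suppresses the O4→O5 acyl shift that base would trigger, and no stereocentre is touched.

**Compound list**
1 | (S)-malic acid | OC(=O)C[C@H](O)C(=O)O | starting material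
2 | (S)-2-(2,2-dimethyl-5-oxo-1,3-dioxolan-4-yl)acetic acid | OC(=O)C[C@@H]1OC(C)(C)OC1=O | intermediate
3 | (S)-5-(2-hydroxyethyl)-2,2-dimethyl-1,3-dioxolan-4-one | OCC[C@@H]1OC(C)(C)OC1=O | intermediate
4 | (S)-2-(2,2-dimethyl-5-oxo-1,3-dioxolan-4-yl)acetaldehyde | O=CC[C@@H]1OC(C)(C)OC1=O | intermediate
5 | 3-(methoxymethoxy)prop-1-ene | C=CCOCOC | starting material
6 | (Z)-3-(methoxymethoxy)allyllithium | [Li]C/C=C\OCOC | intermediate
7 | lithium [(Z)-3-(methoxymethoxy)allyl](methoxy)diisopinocampheylborate | [Li+].COCO/C=C\C[B-](OC)([C@@H]1C[C@@H]2C[C@H]([C@H]1C)C2(C)C)[C@@H]1C[C@@H]2C[C@H]([C@H]1C)C2(C)C | intermediate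
8 | [(Z)-3-(methoxymethoxy)allyl]diisopinocampheylborane (Ipc from (+)-α-pinene) | COCO/C=C\CB([C@@H]1C[C@@H]2C[C@H]([C@H]1C)C2(C)C)[C@@H]1C[C@@H]2C[C@H]([C@H]1C)C2(C)C | intermediate
9 | O3-diisopinocampheylborinate of 10 | C=C[C@@H](OCOC)[C@H](OB([C@@H]1C[C@@H]2C[C@H]([C@H]1C)C2(C)C)[C@@H]1C[C@@H]2C[C@H]([C@H]1C)C2(C)C)C[C@@H]1OC(C)(C)OC1=O | intermediate
10 | (S)-5-[(2R,3R)-2-hydroxy-3-(methoxymethoxy)pent-4-en-1-yl]-2,2-dimethyl-1,3-dioxolan-4-one | C=C[C@@H](OCOC)[C@H](O)C[C@@H]1OC(C)(C)OC1=O | intermediate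
11 | (S)-5-[(2R,3R)-2-(tert-butyldimethylsilyloxy)-3-(methoxymethoxy)pent-4-en-1-yl]-2,2-dimethyl-1,3-dioxolan-4-one | C=C[C@@H](OCOC)[C@H](O[Si](C)(C)C(C)(C)C)C[C@@H]1OC(C)(C)OC1=O | intermediate
12 | (S)-5-[(2R,3R)-2-(tert-butyldimethylsilyloxy)-3-hydroxypent-4-en-1-yl]-2,2-dimethyl-1,3-dioxolan-4-one | C=C[C@@H](O)[C@H](O[Si](C)(C)C(C)(C)C)C[C@@H]1OC(C)(C)OC1=O | intermediate
13 | (3S,5R,6R)-5-(tert-butyldimethylsilyloxy)-3-hydroxy-6-vinyltetrahydro-2H-pyran-2-one | C=C[C@H]1OC(=O)[C@@H](O)C[C@H]1O[Si](C)(C)C(C)(C)C | intermediate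
14 | (3S,5R,6R)-3,5-bis(tert-butyldimethylsilyloxy)-6-vinyltetrahydro-2H-pyran-2-one | C=C[C@H]1OC(=O)[C@@H](O[Si](C)(C)C(C)(C)C)C[C@H]1O[Si](C)(C)C(C)(C)C | intermediate
15 | (2R,3R)-3,5-bis(tert-butyldimethylsilyloxy)-6-(trimethylsilyloxy)-2-vinyl-3,4-dihydro-2H-pyran | C=C[C@H]1OC(O[Si](C)(C)C)=C(O[Si](C)(C)C(C)(C)C)C[C@H]1O[Si](C)(C)C(C)(C)C | intermediate
16 | trimethylsilyl (1R,5R)-1,5-bis(tert-butyldimethylsilyloxy)cyclohex-3-ene-1-carboxylate | CC(C)(C)[Si](C)(C)O[C@@]1(C(=O)O[Si](C)(C)C)C[C@@H](O[Si](C)(C)C(C)(C)C)C=CC1 | intermediate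
17 | (1R,5R)-1,5-bis(tert-butyldimethylsilyloxy)cyclohex-3-ene-1-carboxylic acid (silyloxy groups cis) | CC(C)(C)[Si](C)(C)O[C@@]1(C(=O)O)C[C@@H](O[Si](C)(C)C(C)(C)C)C=CC1 | intermediate
18 | (1R,5R)-1,5-dihydroxycyclohex-3-ene-1-carboxylic acid | O[C@@]1(C(=O)O)C[C@@H](O)C=CC1 | intermediate
19 | 2,4-dihydroxy-7-oxabicyclo[4.1.0]heptane-4-carboxylic acid (C4–C5 epoxide; epoxide O, O3 and O1 on one face, CO2H on the other) | O[C@@]1(C(=O)O)C[C@@H](O)[C@H]2O[C@H]2C1 | intermediate
20 | (1S,3R,4R,5R)-1,3,4-trihydroxy-6-oxabicyclo[3.2.1]octan-7-one (quinide) | O[C@@]12C[C@@H](O)[C@@H](O)[C@@H](C1)OC2=O | intermediate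
21 | caffeic acid | OC(=O)/C=C/c1ccc(O)c(O)c1 | starting material
22 | (E)-3-(3,4-diacetoxyphenyl)acrylic acid | OC(=O)/C=C/c1ccc(OC(C)=O)c(OC(C)=O)c1 | intermediate
23 | (E)-3-(3,4-diacetoxyphenyl)acryloyl chloride | ClC(=O)/C=C/c1ccc(OC(C)=O)c(OC(C)=O)c1 | intermediate
24 | 3-O-[(E)-3,4-diacetoxycinnamoyl]-1,5-quinide | O[C@@]12C[C@@H](OC(=O)/C=C/c3ccc(OC(C)=O)c(OC(C)=O)c3)[C@@H](O)[C@@H](C1)OC2=O | intermediate
25 | p-coumaric acid | OC(=O)/C=C/c1ccc(O)cc1 | starting material
26 | (E)-3-(4-acetoxyphenyl)acrylic acid | OC(=O)/C=C/c1ccc(OC(C)=O)cc1 | intermediate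
27 | (E)-3-(4-acetoxyphenyl)acryloyl chloride | ClC(=O)/C=C/c1ccc(OC(C)=O)cc1 | intermediate
28 | 3-O-[(E)-3,4-diacetoxycinnamoyl]-4-O-[(E)-4-acetoxycinnamoyl]-1,5-quinide | O[C@@]12C[C@@H](OC(=O)/C=C/c3ccc(OC(C)=O)c(OC(C)=O)c3)[C@@H](OC(=O)/C=C/c3ccc(OC(C)=O)cc3)[C@@H](C1)OC2=O | intermediate
29 | (1R,3R,4S,5R)-3-O-caffeoyl-4-O-p-coumaroylquinic acid (CNP0077575.1) | O=C(/C=C/c1ccc(O)cc1)O[C@H]1[C@H](O)C[C@](O)(C(=O)O)C[C@H]1OC(=O)/C=C/c1ccc(O)c(O)c1 | target

**Total steps:** 17. **Longest linear sequence:** 13 (steps 1–10, 13, 16, 17).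

**Steps most likely to fail**

1. Step 8.
   - What may go wrong: silylation on carbon instead of oxygen; hydrolytic or thermal decay of the ketene acetal; or a boat array too crowded by the C3 silyloxy group for the shift to compete.
   - Fallback, from 4 back to 17: C1–C6 is made by enolate alkylation and the ring is closed at C4=C5 by metathesis.
   - CH2=CHMgBr adds to 4 in THF at −78 °C, and the alkoxide closes on C7 with loss of acetone. The malate centre makes the two C3 epimers diastereomers, so chromatography should give the trans lactone (3S,5R)-3-hydroxy-5-vinyldihydrofuran-2(3H)-one F1.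
   - TBSOTf and 2,6-lutidine give (3S,5R)-3-(tert-butyldimethylsilyloxy)-5-vinyldihydrofuran-2(3H)-one F2.
   - LiN(i-Pr)2 followed by allyl bromide (THF, −78 °C) should alkylate the enolate on the face away from the vinyl group. This places C6 trans to C4 across the lactone, and hence O1 cis to O3, in (3R,5R)-3-allyl-3-(tert-butyldimethylsilyloxy)-5-vinyldihydrofuran-2(3H)-one F3.
   - LiOH in aqueous THF opens the lactone to lithium (2R,4R)-2-allyl-2-(tert-butyldimethylsilyloxy)-4-hydroxyhex-5-enoate F4. This is silylated as the salt (TBSOTf, 2,6-lutidine) to tert-butyldimethylsilyl (2R,4R)-2-allyl-2,4-bis(tert-butyldimethylsilyloxy)hex-5-enoate F5.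
   - K2CO3 in aqueous MeOH frees (2R,4R)-2-allyl-2,4-bis(tert-butyldimethylsilyloxy)hex-5-enoic acid F6. Second-generation Grubbs catalyst in CH2Cl2 at 40 °C then closes C4=C5 to give 17.

2. Step 6.
   - What may go wrong: loss of the silyl group, or its shift from O3 to O4, in the hot acidic medium, after which O3 closes the five-membered lactone; or incomplete acetal cleavage.
   - Fallback, from 4 back to 12: O4 is unmasked oxidatively instead of by acid.
   - Commercial allyl 4-methoxyphenyl ether is taken through the lithiation and boron sequence of step 4 to [(Z)-3-(4-methoxyphenoxy)allyl]diisopinocampheylborane F7.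
   - F7 should add to 4 with the same facial and syn sense to give (S)-5-[(2R,3R)-2-hydroxy-3-(4-methoxyphenoxy)pent-4-en-1-yl]-2,2-dimethyl-1,3-dioxolan-4-one F8.
   - TBSOTf and 2,6-lutidine give its O3-tert-butyldimethylsilyl ether F9.
   - (NH4)2Ce(NO3)6 in MeCN–H2O at 0 °C removes the electron-rich aryl group under conditions that a secondary silyl ether tolerates. This delivers 12, which is closed to 13 with catalytic PPTS in CH2Cl2 at rt.

3. Step 17.
   - What may go wrong: acetate hydrolysis too slow, so that the long acid exposure begins to cleave the cinnamoyl groups or shift them from O4 to O5; or incomplete lactone opening.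
   - Fallback, from 28 back to 29: phenol release is separated from lactone opening.
   - Immobilised Candida antarctica lipase B with n-BuOH in t-BuOMe at 40 °C should transfer only the three unhindered aryl acetates to the alcohol. This gives 3-O-caffeoyl-4-O-p-coumaroyl-1,5-quinide F10.
   - The lactone alone is then opened by a short treatment with dilute aq. HCl in THF at rt to give 29.

**Further compounds**
F1 | step 8 | (3S,5R)-3-hydroxy-5-vinyldihydrofuran-2(3H)-one | C=C[C@H]1C[C@H](O)C(=O)O1
F2 | step 8 | (3S,5R)-3-(tert-butyldimethylsilyloxy)-5-vinyldihydrofuran-2(3H)-one | C=C[C@H]1C[C@H](O[Si](C)(C)C(C)(C)C)C(=O)O1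
F3 | step 8 | (3R,5R)-3-allyl-3-(tert-butyldimethylsilyloxy)-5-vinyldihydrofuran-2(3H)-one | C=C[C@H]1C[C@@](CC=C)(O[Si](C)(C)C(C)(C)C)C(=O)O1
F4 | step 8 | lithium (2R,4R)-2-allyl-2-(tert-butyldimethylsilyloxy)-4-hydroxyhex-5-enoate | C=C[C@H](O)C[C@@](CC=C)(O[Si](C)(C)C(C)(C)C)C(=O)[O-].[Li+]
F5 | step 8 | tert-butyldimethylsilyl (2R,4R)-2-allyl-2,4-bis(tert-butyldimethylsilyloxy)hex-5-enoate | C=C[C@H](O[Si](C)(C)C(C)(C)C)C[C@@](CC=C)(O[Si](C)(C)C(C)(C)C)C(=O)O[Si](C)(C)C(C)(C)C
F6 | step 8 | (2R,4R)-2-allyl-2,4-bis(tert-butyldimethylsilyloxy)hex-5-enoic acid | C=C[C@H](O[Si](C)(C)C(C)(C)C)C[C@@](CC=C)(O[Si](C)(C)C(C)(C)C)C(=O)O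
F7 | step 6 | [(Z)-3-(4-methoxyphenoxy)allyl]diisopinocampheylborane | COc1ccc(O/C=C\CB([C@@H]2C[C@@H]3C[C@H]([C@H]2C)C3(C)C)[C@@H]2C[C@@H]3C[C@H]([C@H]2C)C3(C)C)cc1
F8 | step 6 | (S)-5-[(2R,3R)-2-hydroxy-3-(4-methoxyphenoxy)pent-4-en-1-yl]-2,2-dimethyl-1,3-dioxolan-4-one | C=C[C@@H](Oc1ccc(OC)cc1)[C@H](O)C[C@@H]1OC(C)(C)OC1=O
F9 | step 6 | (S)-5-[(2R,3R)-2-(tert-butyldimethylsilyloxy)-3-(4-methoxyphenoxy)pent-4-en-1-yl]-2,2-dimethyl-1,3-dioxolan-4-one | C=C[C@@H](Oc1ccc(OC)cc1)[C@H](O[Si](C)(C)C(C)(C)C)C[C@@H]1OC(C)(C)OC1=O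
F10 | step 17 | 3-O-caffeoyl-4-O-p-coumaroyl-1,5-quinide | O[C@@]12C[C@@H](OC(=O)/C=C/c3ccc(O)c(O)c3)[C@@H](OC(=O)/C=C/c3ccc(O)cc3)[C@@H](C1)OC2=O
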